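**Plan**

1. Labdane numbering is used: decalin C1–C10, C17 = methylene carbon on C8, C18/C19 = methyl/CH2OAc on C4, C20 = methyl on C10, C11–C16 = side chain; α = the face of H-5 and C20.
2. Cuts: C12–C13 (alkylzinc + 3-bromobutenolide), then the acetate and the C4–C18 methyl bond, then C1–C2 and C5–C10 together by a retro-Diels–Alder that opens rings A and B at once.
3. Enabling feature: in ring A the C1–C2 and C5–C10 bonds are para-related, so ring A is the cyclohexene of a diene C2=C3–C4=C5 (C4 carrying C19 as a carboxyl) and a dienophile C10(CH3)=C1, with C6–C9 of ring B as tether. C7 is allylic to the C8=C17 methylene and 1,3 to C5, so the C19 carboxyl can be tied to an oxygen on C7 as a temporary δ-lactone and later cut loose as an allylic ester.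
4. Forward: (S)-carvone is degraded to a C9 unit with two differentiated two-carbon arms (C8–C7, C11–C12) plus the isopropenyl group (C10, C1, C20). C17, C6–C4, C19 and C3–C2 are added to the chain, the lactone is closed, one cycloaddition closes rings A and B, and the butenolide is joined last.
5. Stereochemistry: C9 from carvone; the temporary C7 carbinol from a catalyst-controlled propargylation; C5 and C10 (cis ring fusion) from the lactone-templated cycloaddition; C4 from face-selective methylation of the C4 enediolate.

Key step: step 12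

Remark: the SMILES is read literally, so H-5 and C20 are on the same face and rings A/B are cis-fused (4R,5R,9R,10S); this diastereomer, not a trans-fused labdane, is the goal.

**Route**

Step 1
Reactants: 1 (S)-(+)-carvone
Product: 2 (1S,4S,6S)-1-methyl-4-(prop-1-en-2-yl)-7-oxabicyclo[4.1.0]heptan-2-one
Conditions: 30% aq. H2O2, NaOH (cat.), MeOH, 0 °C
Reagents that add atoms: hydrogen peroxide (OO)
Why: Nucleophilic (Weitz–Scheffer) epoxidation attacks only the electron-poor enone double bond and spares the isopropenyl group; the two new centres are destroyed in step 2, so their configuration is immaterial.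

Step 2
Reactants: 2 carvone epoxide
Product: 5 (3S)-5-oxo-3-(prop-1-en-2-yl)pentanoic acid, via keto glycol 3 (not isolated), via dioxo aldehyde 4 (not isolated)
Conditions: H5IO6 (3 equiv), THF/H2O, 0 °C to rt
Reagents that add atoms: water (O); orthoperiodic acid (O[I](O)(O)(O)(O)=O)
Why: Periodic acid should open the epoxide to the glycol and then cleave both the C2–C3 glycol bond and the resulting α-dicarbonyl bond (glycol cleavage), excising carvone C2 and its methyl as acetic acid and leaving the carvone stereocentre (future C9) between an aldehyde arm (C8–C7) and an acid arm (C11–C12).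

Step 3
Reactants: 5 aldehyde acid
Product: 6 methyl (3S)-5-oxo-3-(prop-1-en-2-yl)pentanoate
Conditions: TMSCHN2, MeOH/PhMe, 0 °C
Reagents that add atoms: trimethylsilyldiazomethane (C[Si](C)(C)C=[N+]=[N-])
Why: Diazoalkane esterification methylates the acid under neutral conditions that spare the aldehyde.

Step 4
Reactants: 6 aldehyde ester
Product: 7 methyl (3S)-4-formyl-3-(prop-1-en-2-yl)pent-4-enoate
Conditions: 37% aq. CH2O, pyrrolidine (cat.), EtCO2H (cat.), i-PrOH, 45 °C
Reagents that add atoms: formaldehyde (C=O)
Why: Amine/acid-catalysed Mannich condensation–elimination (α-methylenation of an aldehyde) installs C17 on the only enolisable α-carbon (C8); the C9 hydrogen is cross-conjugated in the product and is not acidified.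

Step 5
Reactants: 7 enal ester
Product: 8 methyl (3S,5S)-5-hydroxy-4-methylidene-3-(prop-1-en-2-yl)oct-7-ynoate
Conditions: allenyltributylstannane, Ti(OiPr)4 (10 mol%), (S)-1,1'-bi-2-naphthol (20 mol%), 4 Å molecular sieves, CH2Cl2, −20 °C
Reagents that add atoms: allenyltributylstannane (C=C=C[Sn](CCCC)(CCCC)CCCC)
Why: Keck-type catalytic asymmetric propargylation (SE2′ addition of the allenylstannane to the aldehyde held by the chiral titanium binaphtholate) adds C6–C4 and should set the temporary C7 carbinol as S under catalyst control; any C7 epimer is a separable diastereomer because C9 is already fixed.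

Step 6
Reactants: 8 hydroxy ester
Product: 9 (3S,5S)-4-methylidene-3-(prop-1-en-2-yl)oct-7-yne-1,5-diol
Conditions: LiAlH4, THF, 0 °C
Reagents that add atoms: none
Why: Hydride reduction of the ester (or of any δ-lactone that 8 forms with its C7 hydroxyl) gives the C12 alcohol without touching the alkyne or the alkenes.

Step 7
Reactants: 9 diol
Product: 10 (3S,5S)-1,5-bis[(tert-butyldimethylsilyl)oxy]-4-methylidene-3-(prop-1-en-2-yl)oct-7-yne
Conditions: TBSOTf, 2,6-lutidine, CH2Cl2, −78 to 0 °C
Reagents that add atoms: tert-butyldimethylsilyl triflate (CC(C)(C)[Si](C)(C)OS(=O)(=O)C(F)(F)F)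
Why: Silyl triflate silylation protects both hydroxyls, so that the acetylide step and the two palladium-catalysed steps are run with a silyl ether, not an ionisable ester, at allylic C7.

Step 8
Reactants: 10 bis-silyl ether
Product: 12 methyl (5S,7S)-5,9-bis[(tert-butyldimethylsilyl)oxy]-6-methylidene-7-(prop-1-en-2-yl)non-2-ynoate, via lithium acetylide 11 (not isolated)
Conditions: n-BuLi, THF, −78 °C; then ClCO2Me, −78 to 0 °C
Reagents that add atoms: methyl chloroformate (COC(=O)Cl)
Why: Deprotonation of the terminal alkyne and acylation of the acetylide introduce C19 at the ester oxidation level.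

Step 9
Reactants: 12 ynoate
Product: 13 methyl (2E,5S,7S)-5,9-bis[(tert-butyldimethylsilyl)oxy]-6-methylidene-7-(prop-1-en-2-yl)-2-(tributylstannyl)non-2-enoate
Conditions: Bu3SnH, Pd(PPh3)4 (cat.), THF, 0 °C to rt
Reagents that add atoms: tributyltin hydride (CCCC[SnH](CCCC)CCCC)
Why: Palladium-catalysed syn-hydrostannation of a 2-alkynoate puts tin on the α-carbon (C4) and hydrogen on C5, so the C6 chain ends cis to the ester, the geometry needed for lactonisation and for the diene.

Step 10
Reactants: 13 α-stannyl enoate
Product: 14 methyl (2Z,5S,7S)-5,9-bis[(tert-butyldimethylsilyl)oxy]-2-ethenyl-6-methylidene-7-(prop-1-en-2-yl)non-2-enoate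
Conditions: vinyl bromide, Pd2(dba)3 (cat.), AsPh3, CuI, NMP, 40 °C
Reagents that add atoms: vinyl bromide (C=CBr)
Why: Stille coupling with retention of alkene geometry attaches the C3=C2 vinyl group to C4 and completes the 2-alkoxycarbonyl-1,3-diene.

Step 11
Reactants: 14 triene ester
Product: 16 (6S)-3-ethenyl-6-[(3S)-5-hydroxy-3-(prop-1-en-2-yl)pent-1-en-2-yl]-5,6-dihydro-2H-pyran-2-one, via dihydroxy ester 15 (not isolated)
Conditions: HF·pyridine, THF, 0 °C to rt; then PPTS (cat.), PhMe, 40 °C
Reagents that add atoms: none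
Why: Desilylation frees both hydroxyls, and the C7 hydroxyl, held cis to the ester across C4=C5, should lactonise to the temporary six-membered ring.

Step 12
Reactants: 16 vinyl lactone
Product: 17 tricyclic lactone: cis-fused octalin (C3=C4, C8=C17 methylene, C10 methyl, C9 2-hydroxyethyl) whose C19 carboxyl on C4 is lactonised onto the oxygen at C7 (5R,7S,9S,10S)
Conditions: PhMe (0.005 M), BHT (cat.), 130 °C, sealed tube
Reagents that add atoms: none
Why: A concerted thermal [4+2] cycloaddition joins the lactone diene C2=C3–C4=C5 to the unactivated isopropenyl group C10=C1, the closest known type being the intramolecular Diels–Alder reaction of 1,3,9-decatrienes that carry a 2-alkoxycarbonyl diene. Ring A is formed by the cycloaddition itself (new bonds C1–C2 and C5–C10, new C3=C4 alkene), and ring B is closed at the same moment by the C5–C10 bond across the four-atom tether C6–C9, as a chair inside a bicyclo[3.3.1] lactone transition state. The six-membered lactone holds C7 syn-clinal to C4 about the C5–C6 bond, which is the cis-fused (tether-endo) arrangement, whereas the trans-fused mode needs C7 anti to C4 and cannot be reached from that ring. C5 and C10 are set by C7, which fixes the diene face, and by C9, whose side chain must be equatorial because the axial site points into the lactone carbonyl, so H-5, C20 and the C9 side chain all end on the face opposite the bridge. The step needs cis ring fusion, one diene face and the isopropenyl rather than the C8 methylene as dienophile; the lactone and the matched 7S,9S pair secure the first two, and the C8 methylene is only two atoms from C5 and cannot span the diene. High dilution and a radical inhibitor are meant to hold back dimerisation of the vinyl lactone.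

Step 13
Reactants: 17 tricyclic lactone
Product: 18 (4aS,5R,8aR)-5-(2-hydroxyethyl)-4a-methyl-6-methylidene-3,4,4a,5,6,7,8,8a-octahydronaphthalene-1-carboxylic acid
Conditions: Pd2(dba)3 (cat.), PBu3, HCO2H, Et3N, THF, 45 °C
Reagents that add atoms: none
Why: Palladium-catalysed formate hydrogenolysis of an allylic ester (Tsuji–Trost ionisation of the C7–O bond, then hydride transfer from the palladium formate to the more substituted allyl terminus C7) removes the temporary ring, returns C7 as a methylene beside the 8(17)-alkene and releases the C19 acid.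

Step 14
Reactants: 18 unsaturated acid
Product: 20 (1R,4aS,5R,8aR)-5-(2-hydroxyethyl)-1,4a-dimethyl-6-methylidenedecahydronaphthalene-1-carboxylic acid, via trilithium enediolate 19 (not isolated)
Conditions: Li, NH3(l)/THF, t-BuOH (1 equiv), −78 °C; then MeI, −78 to −33 °C
Reagents that add atoms: iodomethane (CI)
Why: Dissolving-metal reduction of the α,β-unsaturated carboxylate gives the C4 enediolate, whose C-methylation creates the quaternary centre; in the conformer that avoids allylic strain between the enediolate oxygens and C6, C20 lies syn-axial over the α face of C4, so iodomethane should enter from the β face (anti to the angular methyl, as in reductive methylations of trans-fused resin-acid precursors) and leave the carboxyl α, cis to H-5 and C20.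

Step 15
Reactants: 20 saturated acid
Product: 21 [(1R,4aS,5R,8aR)-5-(2-hydroxyethyl)-1,4a-dimethyl-6-methylidenedecahydronaphthalen-1-yl]methanol
Conditions: LiAlH4, THF, reflux
Reagents that add atoms: none
Why: LiAlH4 reduces the hindered carboxylic acid to the neopentyl C19 alcohol.

Step 16
Reactants: 21 diol
Product: 22 [(1R,4aS,5R,8aR)-5-(2-iodoethyl)-1,4a-dimethyl-6-methylidenedecahydronaphthalen-1-yl]methanol
Conditions: I2, PPh3, imidazole, CH2Cl2, 0 °C
Reagents that add atoms: iodine (II)
Why: Appel-type iodination should be selective for the unhindered primary C12 alcohol, since displacement at the neopentyl C19 carbinol is far slower.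

Step 17
Reactants: 22 iodo alcohol
Product: 23 [(1R,4aS,5R,8aR)-5-(2-iodoethyl)-1,4a-dimethyl-6-methylidenedecahydronaphthalen-1-yl]methyl acetate
Conditions: Ac2O, Et3N, DMAP (cat.), CH2Cl2, 0 °C to rt
Reagents that add atoms: acetic anhydride (CC(=O)OC(C)=O)
Why: Nucleophile-catalysed acylation esterifies the remaining neopentyl alcohol.

Step 18
Reactants: 23 iodo acetate; 24 3-bromofuran-2(5H)-one
Product: 26 [(1R,4aS,5R,8aR)-1,4a-dimethyl-6-methylidene-5-[2-(2-oxo-2,5-dihydrofuran-3-yl)ethyl]decahydronaphthalen-1-yl]methyl acetate, via alkylzinc iodide 25 (not isolated)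
Conditions: Zn dust, LiCl, THF, 40 °C; then 24, Pd(OAc)2 (cat.), 2-dicyclohexylphosphino-2',6'-dimethoxybiphenyl, THF, rt
Reagents that add atoms: none
Why: Zinc insertion into the primary iodide and Negishi coupling of the alkylzinc with the α-bromobutenolide form the C12–C13 bond under conditions that should tolerate the acetate, the butenolide and the exocyclic alkene.

**Compound list**

1 | (S)-(+)-carvone, (5S)-2-methyl-5-(prop-1-en-2-yl)cyclohex-2-en-1-one | CC1=CC[C@@H](CC1=O)C(C)=C | starting material
2 | (1S,4S,6S)-1-methyl-4-(prop-1-en-2-yl)-7-oxabicyclo[4.1.0]heptan-2-one | C[C@]12O[C@H]1C[C@@H](CC2=O)C(C)=C | intermediate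
3 | (2S,3R,5S)-2,3-dihydroxy-2-methyl-5-(prop-1-en-2-yl)cyclohexan-1-one (keto glycol, not isolated) | C[C@]1(O)[C@H](O)C[C@@H](CC1=O)C(C)=C | intermediate
4 | (3S)-5,6-dioxo-3-(prop-1-en-2-yl)heptanal (dioxo aldehyde, not isolated) | C=C(C)[C@@H](CC=O)CC(=O)C(C)=O | intermediate
5 | (3S)-5-oxo-3-(prop-1-en-2-yl)pentanoic acid | C=C(C)[C@@H](CC=O)CC(=O)O | intermediate
6 | methyl (3S)-5-oxo-3-(prop-1-en-2-yl)pentanoate | C=C(C)[C@@H](CC=O)CC(=O)OC | intermediate
7 | methyl (3S)-4-formyl-3-(prop-1-en-2-yl)pent-4-enoate | C=C(C)[C@@H](C(=C)C=O)CC(=O)OC | intermediate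
8 | methyl (3S,5S)-5-hydroxy-4-methylidene-3-(prop-1-en-2-yl)oct-7-ynoate | C=C(C)[C@@H](C(=C)[C@@H](O)CC#C)CC(=O)OC | intermediate
9 | (3S,5S)-4-methylidene-3-(prop-1-en-2-yl)oct-7-yne-1,5-diol | C=C(C)[C@@H](C(=C)[C@@H](O)CC#C)CCO | intermediate
10 | (3S,5S)-1,5-bis[(tert-butyldimethylsilyl)oxy]-4-methylidene-3-(prop-1-en-2-yl)oct-7-yne | C=C(C)[C@@H](C(=C)[C@@H](O[Si](C)(C)C(C)(C)C)CC#C)CCO[Si](C)(C)C(C)(C)C | intermediate
11 | lithium acetylide of 10 (not isolated) | C=C(C)[C@@H](C(=C)[C@@H](O[Si](C)(C)C(C)(C)C)CC#C[Li])CCO[Si](C)(C)C(C)(C)C | intermediate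
12 | methyl (5S,7S)-5,9-bis[(tert-butyldimethylsilyl)oxy]-6-methylidene-7-(prop-1-en-2-yl)non-2-ynoate | C=C(C)[C@@H](C(=C)[C@@H](O[Si](C)(C)C(C)(C)C)CC#CC(=O)OC)CCO[Si](C)(C)C(C)(C)C | intermediate
13 | methyl (2E,5S,7S)-5,9-bis[(tert-butyldimethylsilyl)oxy]-6-methylidene-7-(prop-1-en-2-yl)-2-(tributylstannyl)non-2-enoate | C=C(C)[C@@H](C(=C)[C@@H](O[Si](C)(C)C(C)(C)C)C/C=C(/[Sn](CCCC)(CCCC)CCCC)C(=O)OC)CCO[Si](C)(C)C(C)(C)C | intermediate
14 | methyl (2Z,5S,7S)-5,9-bis[(tert-butyldimethylsilyl)oxy]-2-ethenyl-6-methylidene-7-(prop-1-en-2-yl)non-2-enoate | C=C(C)[C@@H](C(=C)[C@@H](O[Si](C)(C)C(C)(C)C)C/C=C(/C=C)C(=O)OC)CCO[Si](C)(C)C(C)(C)C | intermediate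
15 | methyl (2Z,5S,7S)-2-ethenyl-5,9-dihydroxy-6-methylidene-7-(prop-1-en-2-yl)non-2-enoate (dihydroxy ester, not isolated) | C=C(C)[C@@H](C(=C)[C@@H](O)C/C=C(/C=C)C(=O)OC)CCO | intermediate
16 | (6S)-3-ethenyl-6-[(3S)-5-hydroxy-3-(prop-1-en-2-yl)pent-1-en-2-yl]-5,6-dihydro-2H-pyran-2-one | C=C(C)[C@@H](C(=C)[C@@H]1CC=C(C=C)C(=O)O1)CCO | intermediate
17 | tricyclic lactone (labdane numbering, 5R,7S,9S,10S): cis-fused octalin with C3=C4, C8=C17 methylene, C10 methyl, C9 2-hydroxyethyl, and the C19 carboxyl on C4 closed as a δ-lactone onto O–C7 | C=C1[C@@H]3C[C@H]2C(C(=O)O3)=CCC[C@@]2(C)[C@@H]1CCO | intermediate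
18 | (4aS,5R,8aR)-5-(2-hydroxyethyl)-4a-methyl-6-methylidene-3,4,4a,5,6,7,8,8a-octahydronaphthalene-1-carboxylic acid | C=C1CC[C@H]2C(C(=O)O)=CCC[C@@]2(C)[C@@H]1CCO | intermediate
19 | trilithium salt (C4 enediolate and C12 alkoxide) of the 3,4-dihydro form of 18 (not isolated) | C=C1CC[C@H]2C(=C([O-])[O-])CCC[C@@]2(C)[C@@H]1CC[O-].[Li+].[Li+].[Li+] | intermediate
20 | (1R,4aS,5R,8aR)-5-(2-hydroxyethyl)-1,4a-dimethyl-6-methylidenedecahydronaphthalene-1-carboxylic acid | C=C1CC[C@H]2[C@](C)(C(=O)O)CCC[C@@]2(C)[C@@H]1CCO | intermediate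
21 | [(1R,4aS,5R,8aR)-5-(2-hydroxyethyl)-1,4a-dimethyl-6-methylidenedecahydronaphthalen-1-yl]methanol | C=C1CC[C@H]2[C@](C)(CO)CCC[C@@]2(C)[C@@H]1CCO | intermediate
22 | [(1R,4aS,5R,8aR)-5-(2-iodoethyl)-1,4a-dimethyl-6-methylidenedecahydronaphthalen-1-yl]methanol | C=C1CC[C@H]2[C@](C)(CO)CCC[C@@]2(C)[C@@H]1CCI | intermediate
23 | [(1R,4aS,5R,8aR)-5-(2-iodoethyl)-1,4a-dimethyl-6-methylidenedecahydronaphthalen-1-yl]methyl acetate | C=C1CC[C@H]2[C@](C)(COC(C)=O)CCC[C@@]2(C)[C@@H]1CCI | intermediate
24 | 3-bromofuran-2(5H)-one | O=C1OCC=C1Br | starting material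
25 | alkylzinc iodide from 23 (not isolated) | C=C1CC[C@H]2[C@](C)(COC(C)=O)CCC[C@@]2(C)[C@@H]1CC[Zn]I | intermediate
26 | [(1R,4aS,5R,8aR)-1,4a-dimethyl-6-methylidene-5-[2-(2-oxo-2,5-dihydrofuran-3-yl)ethyl]decahydronaphthalen-1-yl]methyl acetate | C=C1CC[C@H]2[C@](C)(COC(C)=O)CCC[C@@]2(C)[C@@H]1CCC1=CCOC1=O | target

**Step count**

Total steps: 18. Longest linear sequence: 18 steps (from 1; 24 enters in the last step).

**Steps most likely to fail**

Step 14. What may go wrong is poor facial selectivity in the C-methylation: the cis-fused enediolate is conformationally mobile and its β face is flanked by axial C6, so part of the alkylation may occur on the α face. The fallback fixes C4 while the lactone bridge is still in place and lets the bridge carbon become the methyl group. It sets out from 17 and comes back at 21. Conjugate reduction of 17 with LiBH(s-Bu)3 and trapping of the lactone enolate (and of the C12 alkoxide) with benzyl chloromethyl ether should give the saturated bridged lactone F4. In F4 the new benzyloxymethyl group can only sit on the face opposite the bridge, which is the α (C19) position. Formate hydrogenolysis as in step 13 would open it to the 4β-carboxylic acid F5. LiAlH4 would give the 4β-hydroxymethyl compound F6, Dess–Martin periodinane the 4β-aldehyde F7, and Wolff–Kishner reduction (N2H4·H2O, KOH, diethylene glycol, 200 °C) the 4β-methyl compound F8. Li/NH3 would then remove the benzyl ether and the benzyloxymethyl ether to return diol 21.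

Step 12. What may go wrong is slow cycloaddition through the bridged transition state, which would let the vinyl lactone dimerise or let a boat-like ring B leak into the trans-fused series. The fallback drops the temporary ring and removes the C7 oxygen before the cycloaddition. It sets out from 15 (isolated by omitting the acid treatment of step 11) and comes back at 18. Formic acetic anhydride/pyridine should give the bis-formate F1. Pd2(dba)3/PBu3 would then effect decarboxylative hydrogenolysis of the allylic C7 formate to the C7-deoxy triene formate F2. Conventional thermolysis of this 1,3,9-decatriene (PhMe, 170 °C) should give the cycloadduct F3. Its ring fusion then rests only on the diene substituent and the angular methyl, so the cis-fused isomer F3 would have to be separated from its trans-fused epimer. Saponification (LiOH, THF/MeOH/H2O) returns acid 18.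

Step 18. What may go wrong is β-hydride elimination or protonolysis of the alkylzinc, or decomposition of the bromobutenolide under the coupling conditions. The fallback is enolate alkylation followed by sulfoxide elimination. It sets out from 23 and comes back at 26. The lithium enolate of 3-(phenylsulfanyl)oxolan-2-one (LDA, THF/HMPA) would be alkylated by 23 to the α-phenylsulfanyl lactone F9 (mixture at C13). Oxidation with mCPBA (1 equiv, −78 °C) should give the sulfoxide F10, and syn-elimination in PhMe at 110 °C should give 26; attack of the enolate on the acetate is the point to watch.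

**Further compounds**

F1 | step 12 | methyl (2Z,5S,7S)-2-ethenyl-5,9-bis(formyloxy)-6-methylidene-7-(prop-1-en-2-yl)non-2-enoate | C=C(C)[C@@H](C(=C)[C@@H](OC=O)C/C=C(/C=C)C(=O)OC)CCOC=O
F2 | step 12 | methyl (2Z,7S)-2-ethenyl-9-(formyloxy)-6-methylidene-7-(prop-1-en-2-yl)non-2-enoate | C=C(C)[C@@H](C(=C)CC/C=C(/C=C)C(=O)OC)CCOC=O
F3 | step 12 | methyl (4aS,5R,8aR)-5-[2-(formyloxy)ethyl]-4a-methyl-6-methylidene-3,4,4a,5,6,7,8,8a-octahydronaphthalene-1-carboxylate | C=C1CC[C@H]2C(C(=O)OC)=CCC[C@@]2(C)[C@@H]1CCOC=O
F4 | step 14 | 3,4-dihydro derivative of 17 with a 4α-benzyloxymethyl group and a benzyloxymethyl ether on O-12 (lactone carbonyl 4β) | C=C1[C@@H]3C[C@H]2[C@@](COCc4ccccc4)(C(=O)O3)CCC[C@@]2(C)[C@@H]1CCOCOCc1ccccc1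
F5 | step 14 | 4α-benzyloxymethyl 4β-carboxylic acid with C7 methylene, 8(17)-alkene and O-12 benzyloxymethyl ether | C=C1CC[C@H]2[C@@](COCc3ccccc3)(C(=O)O)CCC[C@@]2(C)[C@@H]1CCOCOCc1ccccc1
F6 | step 14 | 4α-benzyloxymethyl 4β-hydroxymethyl analogue of F5 | C=C1CC[C@H]2[C@@](COCc3ccccc3)(CO)CCC[C@@]2(C)[C@@H]1CCOCOCc1ccccc1
F7 | step 14 | 4α-benzyloxymethyl 4β-carbaldehyde analogue of F5 | C=C1CC[C@H]2[C@@](COCc3ccccc3)(C=O)CCC[C@@]2(C)[C@@H]1CCOCOCc1ccccc1
F8 | step 14 | 19-O-benzyl, 12-O-benzyloxymethyl derivative of diol 21 (4β-methyl) | C=C1CC[C@H]2[C@@](COCc3ccccc3)(C)CCC[C@@]2(C)[C@@H]1CCOCOCc1ccccc1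
F9 | step 18 | 13-(phenylsulfanyl)-13,14-dihydro derivative of 26 (mixture at C13) | C=C1CC[C@H]2[C@](C)(COC(C)=O)CCC[C@@]2(C)[C@@H]1CCC1(Sc2ccccc2)CCOC1=O
F10 | step 18 | sulfoxide of F9 (mixture at C13 and sulfur) | C=C1CC[C@H]2[C@](C)(COC(C)=O)CCC[C@@]2(C)[C@@H]1CCC1(S(=O)c2ccccc2)CCOC1=O
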